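Vidalol A is cut at two neighbouring positions of ring A at once: the C1–C7 bond to the benzylic carbon and the C2–Br bond. Both are made in a single flask from the C1–C2 aryne of ring A, which accepts a 2,4,6-trimethoxybenzyl Grignard reagent at C1 and electrophilic bromine at the resulting C2 carbanion. The step exploits the contiguous C1 (benzyl), C2 (Br), C3 (Br) array: the C3 bromine, already in place, polarises the aryne so that carbon enters at the remote C1. The precursor is a 4,5-dimethoxybenzene carrying iodine at C1, a 4-chlorobenzenesulfonate at C2 and bromine at C3. Ring B bromination and global demethylation finish the synthesis.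

Key step: step 6

**Numbering.** Ring A is the dibromocatechol ring: C1 bears the methylene C7, C2 and C3 bear bromine, C4 and C5 bear oxygen, and C6 bears hydrogen. Ring B is the bromophloroglucinol ring. The target has no stereocentre.

**Assumption.** 2-Bromo-3,4-dimethoxybenzaldehyde (1) is taken as a catalogue compound. It is otherwise two routine steps from isovanillin (bromination, then O-methylation).

**Design points.**
- (a) The C3 bromine comes with the starting material and iodine enters last. No source of electrophilic bromine ever meets an iodophenol, so ipso halogen exchange and regiochemical doubt are avoided.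
- (b) The benzylic carbanion is released from a methyl ether. The corresponding halides ionise too easily to be handled. A sulfide precursor would leave one equivalent of thiolate, an excellent aryne trap, in the Grignard solution.
- (c) In the magnesiated sulfonate the only leaving group next to magnesium is the C2 sulfonate. The C3 bromide becomes a threat only after the carbon nucleophile has added and magnesium sits at C2, so the key step has a temperature ceiling.

## Route

Step 1
Reactants: 1 2-bromo-3,4-dimethoxybenzaldehyde
Product: 3 2-bromo-3,4-dimethoxyphenol, via aryl formate 2 (not isolated)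
Conditions: mCPBA (1.3 equiv), CH2Cl2, 0 °C → rt; aq Na2S2O3/NaHCO3 wash; K2CO3 (0.2 equiv), MeOH, rt
Reagents that add atoms: 3-chloroperoxybenzoic acid (mCPBA), OOC(=O)c1cccc(Cl)c1
Why: Baeyer–Villiger oxidation of an electron-rich benzaldehyde, in which the aryl group (para to a methoxy group) migrates in preference to hydride, followed by mild methanolysis of the formate, so the bromine that becomes C3 is bought in place next to the new C2 oxygen instead of being won by a selective halogenation.

Step 2
Reactants: 3 2-bromo-3,4-dimethoxyphenol
Product: 4 2-bromo-6-iodo-3,4-dimethoxyphenol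
Conditions: NIS (1.05 equiv), TsOH·H2O (10 mol%), dry MeCN, 0 °C → rt, dark
Reagents that add atoms: N-iodosuccinimide, O=C1CCC(=O)N1I
Why: Electrophilic aromatic iodination should go to the only free position ortho to the phenol and para to the C4 methoxy group (the future C1), the other free carbon (C6) being meta to the hydroxyl, and an iodonium source does not displace the bromine already present.

Step 3
Reactants: 4 2-bromo-6-iodo-3,4-dimethoxyphenol; 5 4-chlorobenzenesulfonyl chloride
Product: 6 2-bromo-6-iodo-3,4-dimethoxyphenyl 4-chlorobenzenesulfonate
Conditions: Et3N (1.5 equiv), DMAP (10 mol%), CH2Cl2, 0 °C → rt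
Reagents that add atoms: none
Why: Base-mediated O-sulfonylation of a phenol, with DMAP as nucleophilic catalyst to overcome the two flanking halogens, leaves aryl halides and methyl ethers untouched.

Step 4
Reactants: 7 1,3,5-trimethoxybenzene
Product: 9 1,3,5-trimethoxy-2-(methoxymethyl)benzene, via 2,4,6-trimethoxyphenyllithium 8 (not isolated)
Conditions: nBuLi (1.1 equiv), THF, 0 °C → rt; MOMCl (1.2 equiv), −78 °C → rt; purification on Et3N-deactivated silica
Reagents that add atoms: chloromethyl methyl ether, COCCl
Why: Directed ortho-lithiation between two methoxy groups (all three ring C–H are equivalent) followed by SN2 alkylation of the aryllithium with the α-chloro ether gives a benzylic leaving group that, unlike a 2,4,6-trimethoxybenzyl halide, can be stored.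

Step 5
Reactants: 9 1,3,5-trimethoxy-2-(methoxymethyl)benzene
Product: 11 2,4,6-trimethoxybenzylmagnesium bromide, via 2,4,6-trimethoxybenzyllithium 10 (not isolated)
Conditions: Li granules (6 equiv), naphthalene (10 mol%), THF, −20 °C; cannulated off the excess Li; MgBr2 (2.2 equiv, 0.5 M in Et2O–THF), −40 °C; solution titrated, kept at −40 °C and used directly
Reagents that add atoms: magnesium bromide, Br[Mg]Br
Why: Arene-catalysed reductive lithiation of a benzyl methyl ether (two single-electron transfers with cleavage of the benzylic C–O bond) followed by lithium-to-magnesium transmetalation gives the Grignard reagent with methoxide as the only anionic by-product, and the second equivalent of MgBr2 ties that up as a poorly nucleophilic magnesium alkoxide.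

Step 6
Reactants: 6 2-bromo-6-iodo-3,4-dimethoxyphenyl 4-chlorobenzenesulfonate; 11 2,4,6-trimethoxybenzylmagnesium bromide
Product: 15 2-[(2,3-dibromo-4,5-dimethoxyphenyl)methyl]-1,3,5-trimethoxybenzene, via magnesiated sulfonate 12 (not isolated), via ring A aryne 13 (not isolated), via C2 arylmagnesium adduct 14 (not isolated)
Conditions: 6, iPrMgCl·LiCl (1.05 equiv), THF, −78 °C, 45 min; 11 (2.0 equiv, precooled), −78 °C, then warmed only until 12 is consumed (expected between −40 and −20 °C, never above −20 °C); recooled to −78 °C, BrCCl2CCl2Br (3.0 equiv) in THF, → 0 °C; MeOH–Et3N, then aq NH4Cl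
Reagents that add atoms: 1,2-dibromo-1,1,2,2-tetrachloroethane, ClC(Cl)(Br)C(Cl)(Cl)Br
Why: Iodine–magnesium exchange at C1 should be complete at −78 °C, where 12 persists, so no iPrMgCl is left when warming lets the C2 sulfonate depart by β-elimination to give aryne 13. Carbomagnesiation of 13 by 11 and halophilic bromination of 14 follow the known three-component pattern of Grignard addition to arynes released from 2-magnesiated aryl sulfonates, with electrophilic quench of the new arylmagnesium. The selectivity needed is regiochemical: the inductively withdrawing C3 bromine distorts the triple bond so that C1 is the more linear and more electrophilic terminus and the developing charge at C2 lies next to bromine, the weak opposing effects of the C4 and C5 methoxy groups roughly cancel, and the bulky nucleophile also prefers C1 beside C6–H. Both ortho carbons of 11 carry methoxy groups, so only its CH2 carbon can bond. Adduct 14 is an ortho-bromoarylmagnesium that could expel MgBr2 across C2–C3, which is why the mixture is kept cold and recooled before the quench, and the basic methanol quench solvolyses the labile benzylic bromide formed from surplus 11. No ring is closed and no stereocentre is created.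

Step 7
Reactants: 15 2-[(2,3-dibromo-4,5-dimethoxyphenyl)methyl]-1,3,5-trimethoxybenzene
Product: 16 2-bromo-4-[(2,3-dibromo-4,5-dimethoxyphenyl)methyl]-1,3,5-trimethoxybenzene
Conditions: NBS (1.0 equiv, in portions), MeCN–CH2Cl2, −20 → 0 °C, dark
Reagents that add atoms: N-bromosuccinimide, O=C1CCC(=O)N1Br
Why: Electrophilic aromatic bromination under ionic conditions should be selective because ring B carries three donor groups and two symmetry-equivalent free positions, ring A is deactivated by two bromines, and the first bromine lowers the reactivity of ring B enough for one equivalent of NBS at low temperature to stop at the monobromide.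

Step 8
Reactants: 16 2-bromo-4-[(2,3-dibromo-4,5-dimethoxyphenyl)methyl]-1,3,5-trimethoxybenzene
Product: 17 vidalol A
Conditions: BBr3 (8 equiv), CH2Cl2, −78 °C → rt, argon; ice-water quench at 0 °C, extraction with EtOAc under argon
Reagents that add atoms: none
Why: Lewis acid mediated cleavage of aryl methyl ethers with BBr3 (coordination to oxygen, then SN2 attack of bromide on methyl), the standard last step for polybrominated phenols, should leave the aryl bromides and the diarylmethane carbon untouched at or below room temperature.

## Compound list

1 | 2-bromo-3,4-dimethoxybenzaldehyde | COc1ccc(C=O)c(Br)c1OC | starting material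
2 | 2-bromo-3,4-dimethoxyphenyl formate | COc1ccc(OC=O)c(Br)c1OC | intermediate
3 | 2-bromo-3,4-dimethoxyphenol | COc1ccc(O)c(Br)c1OC | intermediate
4 | 2-bromo-6-iodo-3,4-dimethoxyphenol | COc1cc(I)c(O)c(Br)c1OC | intermediate
5 | 4-chlorobenzenesulfonyl chloride | O=S(=O)(Cl)c1ccc(Cl)cc1 | starting material
6 | 2-bromo-6-iodo-3,4-dimethoxyphenyl 4-chlorobenzenesulfonate | COc1cc(I)c(OS(=O)(=O)c2ccc(Cl)cc2)c(Br)c1OC | intermediate
7 | 1,3,5-trimethoxybenzene | COc1cc(OC)cc(OC)c1 | starting material
8 | 2,4,6-trimethoxyphenyllithium | [Li]c1c(OC)cc(OC)cc1OC | intermediate
9 | 1,3,5-trimethoxy-2-(methoxymethyl)benzene (2,4,6-trimethoxybenzyl methyl ether) | COCc1c(OC)cc(OC)cc1OC | intermediate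
10 | 2,4,6-trimethoxybenzyllithium | [Li]Cc1c(OC)cc(OC)cc1OC | intermediate
11 | 2,4,6-trimethoxybenzylmagnesium bromide | COc1cc(OC)c(C[Mg]Br)c(OC)c1 | intermediate
12 | 2-bromo-6-(chloromagnesio)-3,4-dimethoxyphenyl 4-chlorobenzenesulfonate | COc1cc([Mg]Cl)c(OS(=O)(=O)c2ccc(Cl)cc2)c(Br)c1OC | intermediate
13 | 3-bromo-4,5-dimethoxybenzyne (C1–C2 aryne of ring A) | COC1=CC#CC(Br)=C1OC | intermediate
14 | {2-bromo-3,4-dimethoxy-6-[(2,4,6-trimethoxyphenyl)methyl]phenyl}magnesium bromide | COc1cc(OC)c(Cc2cc(OC)c(OC)c(Br)c2[Mg]Br)c(OC)c1 | intermediate
15 | 2-[(2,3-dibromo-4,5-dimethoxyphenyl)methyl]-1,3,5-trimethoxybenzene | COc1cc(OC)c(Cc2cc(OC)c(OC)c(Br)c2Br)c(OC)c1 | intermediate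
16 | 2-bromo-4-[(2,3-dibromo-4,5-dimethoxyphenyl)methyl]-1,3,5-trimethoxybenzene | COc1cc(OC)c(Cc2cc(OC)c(OC)c(Br)c2Br)c(OC)c1Br | intermediate
17 | vidalol A, 2-bromo-4-[(2,3-dibromo-4,5-dihydroxyphenyl)methyl]benzene-1,3,5-triol | Oc1cc(Cc2c(O)cc(O)c(Br)c2O)c(Br)c(Br)c1O | target

## Step count and risks

Total step count: 8. Longest linear sequence: 6 (steps 1, 2, 3, 6, 7, 8).

**Step 6 (most likely to fail).**
- The sulfonate may leave only at a temperature at which the adduct already expels its C3 bromide, which would give a second aryne and double benzylation.
- The Grignard reagent may attack the sulfonyl sulfur.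
- The aryne may be captured by its own magnesiated precursor.
- The regiochemical bias may be eroded.

The fallback is a Friedel–Crafts benzylation without any aryne. It sets out from 7 and comes back at 15. Vanillin is brominated twice (Br2, AcOH, the second bromine entering para to the methoxy group with iron powder as catalyst) to 2,3-dibromo-4-hydroxy-5-methoxybenzaldehyde F1. This is O-methylated (MeI, K2CO3, DMF) to 2,3-dibromo-4,5-dimethoxybenzaldehyde F2 and reduced (NaBH4, MeOH) to (2,3-dibromo-4,5-dimethoxyphenyl)methanol F3. F3 then alkylates an excess of 7 under BF3·OEt2 catalysis in CH2Cl2 at 0 °C to give 15.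

**Step 5.**
- Electron transfer into the very electron-rich arene may be sluggish.
- Aryl–oxygen cleavage may compete.
- Proton transfer from a ring C–H flanked by two methoxy groups may quench the benzylic carbanion.

The fallback is a sulfide and tin relay. It sets out from 9 and comes back at 10. Thiophenol and a trace of CF3CO2H in CH2Cl2 exchange the methoxy group through the stabilised benzylic cation to give 2,4,6-trimethoxybenzyl phenyl sulfide F4. Reductive lithiation of F4 follows (Li powder, 4,4'-di-tert-butylbiphenyl 5 mol%, THF, −78 °C); here the electron enters the phenylthio group rather than the donor-rich ring. Quench with one equivalent of Bu3SnCl gives tributyl[(2,4,6-trimethoxyphenyl)methyl]stannane F5. F5 is freed from thiophenol by a basic wash and chromatography on basic alumina. Tin–lithium exchange (nBuLi, THF, −78 °C) then delivers 10 beside inert Bu4Sn, and MgBr2 gives 11 as in step 5.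

**Step 8.**
- Acid may promote loss or migration of the ring B bromine as the phloroglucinol is unveiled.
- Ipso protonation of ring B may cleave the bond to C7.
- The flanked ethers may be cleaved incompletely.
- The catechol may oxidise in air.

The fallback inverts the order of the last two operations. It sets out from 15 and comes back at 17. Compound 15 is demethylated first (BBr3, CH2Cl2, −78 °C → rt) to 2-[(2,3-dibromo-4,5-dihydroxyphenyl)methyl]benzene-1,3,5-triol F6, so that no ring B bromide is ever exposed to BBr3 and HBr. F6 is then monobrominated on the far more nucleophilic phloroglucinol ring with one equivalent of Bu4NBr3 in CH2Cl2–MeOH at −20 °C to give 17.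

Further compounds
F1 | step 6 | 2,3-dibromo-4-hydroxy-5-methoxybenzaldehyde | COc1cc(C=O)c(Br)c(Br)c1O
F2 | step 6 | 2,3-dibromo-4,5-dimethoxybenzaldehyde | COc1cc(C=O)c(Br)c(Br)c1OC
F3 | step 6 | (2,3-dibromo-4,5-dimethoxyphenyl)methanol | COc1cc(CO)c(Br)c(Br)c1OC
F4 | step 5 | 2,4,6-trimethoxybenzyl phenyl sulfide | COc1cc(OC)c(CSc2ccccc2)c(OC)c1
F5 | step 5 | tributyl[(2,4,6-trimethoxyphenyl)methyl]stannane | CCCC[Sn](CCCC)(CCCC)Cc1c(OC)cc(OC)cc1OC
F6 | step 8 | 2-[(2,3-dibromo-4,5-dihydroxyphenyl)methyl]benzene-1,3,5-triol | Oc1cc(O)c(Cc2cc(O)c(O)c(Br)c2Br)c(O)c1
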